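**Retrosynthetic overview**
1. Target 23 ⇐ ketone 22 (C=CH2 from C=O by Wittig) ⇐ iodo ketone 21 (C–I to C–H).
2. Key disconnection: the oxolane of 21 (ether O, the O–CH of ring B, the spiro carbon, the CMe2 carbon, the O–CH of ring C) ⇐ the oxirane of 19 (the same O, the same ring-B CH, the future spiro carbon). The enabling feature is the spiro carbon: it sits between a ring-B C–O bond that is trans to its CMe2 neighbour and a carbonyl-level carbon of ring C, which is the imprint of an invertive 1,2-shift of the CMe2 ring carbon of a cyclopentenol onto an opening oxirane; the second ether carbon is then an alkene carbon four bonds from that oxygen.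
3. 19 ⇐ alkenyl iodide 14 + 2,2-dimethylcyclopent-3-enone 17 (alkenylcerium addition, directed epoxidation).
4. 14 ⇐ trans-decalone 12 ⇐ bromo lactone 9 (Dieckmann closes ring B) ⇐ dienedioate 7 (bromonium-induced cyclization closes ring A) ⇐ 1 + 2 through two Claisen rearrangements.
5. Ring order: ring A (bromocyclohexane), then ring B (second decalin ring), then ring C (methylenecyclohexane, by expansion of the cyclopentene) together with the oxolane in the key step.

Key step: step 14

Remark: the carbinol carbon made in step 12 forms as both epimers and is written without configuration in 18 and 19, because it becomes the carbonyl carbon in step 14. Compounds 3, 4, 6 and 16 are racemic; their stereocentres are destroyed in the following steps. In the text, α is the decalin face of the angular methyl and β the face of the ring-fusion hydrogen.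

**Route**

Step 1
Reactants: 1 tert-butyl acetate; 2 methacrolein
Product: 3 tert-butyl 3-hydroxy-4-methylpent-4-enoate (racemic)
Conditions: LiN(i-Pr)2 (commercial solution), THF, −78 °C; 2; then cold 1 M HCl
Reagents that add atoms: none
Why: Directed aldol addition of the lithium ester enolate to the enal should occur 1,2 at −78 °C, and the racemic carbinol centre is removed in step 2.

Step 2
Reactants: 3 tert-butyl 3-hydroxy-4-methylpent-4-enoate
Product: 5 tert-butyl (3E)-4-methyl-7-oxohept-3-enoate, via allyl vinyl ether 4 (not isolated)
Conditions: CH2=CHOEt (solvent), Hg(OAc)2 (5 mol%), 35 °C; concentrate; toluene, 150 °C (sealed tube)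
Reagents that add atoms: ethyl vinyl ether, C=COCC
Why: Vinyl transfer followed by Claisen rearrangement through a chair transition state with the CH2CO2t-Bu group equatorial should give the E-trisubstituted alkene.

Step 3
Reactants: 5 tert-butyl (3E)-4-methyl-7-oxohept-3-enoate
Product: 6 tert-butyl (3E)-7-hydroxy-4,8-dimethylnona-3,8-dienoate (racemic)
Conditions: CH2=C(CH3)MgBr, THF, −78 °C; then cold 1 M HCl
Reagents that add atoms: isopropenylmagnesium bromide, CC(=C)[Mg]Br
Why: Grignard addition should be selective for the aldehyde over the hindered tert-butyl ester at −78 °C, and the racemic carbinol centre is removed in step 4.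

Step 4
Reactants: 6 tert-butyl (3E)-7-hydroxy-4,8-dimethylnona-3,8-dienoate
Product: 7 11-tert-butyl 1-methyl (4E,8E)-4,8-dimethylundeca-4,8-dienedioate
Conditions: CH3C(OMe)3, EtCO2H (cat.), 110 °C, MeOH distilled off
Reagents that add atoms: trimethyl orthoacetate, CC(OC)(OC)OC
Why: Johnson–Claisen rearrangement of the secondary allylic alcohol through a chair transition state with the chain equatorial should give the second E-trisubstituted alkene.

Step 5
Reactants: 7 11-tert-butyl 1-methyl (4E,8E)-4,8-dimethylundeca-4,8-dienedioate
Product: 9 cis-fused bromo lactone ester, via trans-fused bromo lactone ester 8 (not isolated)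
Conditions: 1,3-dibromo-5,5-dimethylhydantoin (0.55 equiv), chiral BINOL-derived thiophosphoramide (10 mol%), toluene/CH2Cl2, −78 °C; then TfOH (0.2 equiv), CH2Cl2, 0 °C
Reagents that add atoms: 1,3-dibromo-5,5-dimethylhydantoin, CC1(C)N(Br)C(=O)N(Br)C1=O
Why: Lewis-base-catalysed enantioselective bromonium-induced cation–olefin cyclization of the more electron-rich alkene, ended by the tert-butyl ester with loss of isobutene, should close ring A through a chair transition state of the E,E-diene (bromine equatorial, ring methyl axial, the two side chains trans-diequatorial, absolute sense from the catalyst enantiomer), and the acid then equilibrates the kinetic trans-lactone through the tertiary cation to the cis-fused lactone whose oxygen is axial and whose methyl avoids the 1,3-diaxial contact with the other ring methyl.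

Step 6
Reactants: 9 cis-fused bromo lactone ester
Product: 10 tricyclic β-keto lactone
Conditions: KOt-Bu (2.2 equiv), THF, 0 → 23 °C; then 1 M HCl
Reagents that add atoms: none
Why: Dieckmann condensation of the lactone enolate onto the methyl ester should close ring B trans-fused because both arms are equatorial on ring A and the two ring-fusion centres were fixed in step 5 (the other Claisen mode, ester enolate onto the lactone carbonyl, would lead to the same ketone after step 7).

Step 7
Reactants: 10 tricyclic β-keto lactone
Product: 12 bromo hydroxy decalone, via keto acid 11 (not isolated)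
Conditions: LiOH, THF/H2O, 23 °C; then 1 M HCl (pH 2), 50 °C
Reagents that add atoms: none
Why: Saponification by acyl–oxygen cleavage should free the axial tertiary alcohol with retention, and the β-keto acid then decarboxylates.

Step 8
Reactants: 12 bromo hydroxy decalone
Product: 13 hydrazone of 12
Conditions: N2H4·H2O, Et3N, EtOH, 70 °C
Reagents that add atoms: hydrazine (as hydrate), NN
Why: Hydrazone formation at the unhindered ring-B ketone should be clean, since the equatorial neopentyl-type bromide is inert to substitution.

Step 9
Reactants: 13 hydrazone of 12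
Product: 14 alkenyl iodide
Conditions: I2, 1,1,3,3-tetramethylguanidine, THF, 0 °C
Reagents that add atoms: iodine, II
Why: Barton vinyl iodide synthesis should place the alkene toward the CH2 remote from the ring fusion, the same preference as in enolization of trans-fused 2-decalones.

Step 10
Reactants: 15 2,2-dimethylcyclopentane-1,3-dione
Product: 16 3-hydroxy-2,2-dimethylcyclopentan-1-one (racemic)
Conditions: NaBH4 (0.3 equiv), MeOH, −20 °C; then 1 M HCl
Reagents that add atoms: none
Why: Substoichiometric borohydride should reduce one of the two equivalent ketones, and the carbinol centre is removed in step 11.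

Step 11
Reactants: 16 3-hydroxy-2,2-dimethylcyclopentan-1-one
Product: 17 2,2-dimethylcyclopent-3-en-1-one
Conditions: Burgess reagent, toluene, 50 °C
Reagents that add atoms: none
Why: Syn elimination of the sulfamate ester can only occur toward the CH2 side (the other neighbour is quaternary) and the non-basic conditions should keep the β,γ-enone from moving into conjugation.

Step 12
Reactants: 14 alkenyl iodide; 17 2,2-dimethylcyclopent-3-en-1-one
Product: 18 dienediol (both carbinol epimers)
Conditions: 14, t-BuLi (3.1 equiv), THF, −78 °C; CeCl3, −78 °C; 17; then AcOH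
Reagents that add atoms: none
Why: Iodine–lithium exchange (after deprotonation of the hydroxyl) should be far faster than any reaction at the hindered secondary bromide, and the alkenylcerium reagent adds 1,2 to the easily enolized ketone; the new carbinol centre forms as both epimers, which converge in step 14.

Step 13
Reactants: 18 dienediol
Product: 19 epoxy diol
Conditions: VO(acac)2 (5 mol%), t-BuOOH, CH2Cl2, 0 °C
Reagents that add atoms: tert-butyl hydroperoxide, CC(C)(C)OO
Why: Hydroxyl-directed epoxidation should select the allylic trisubstituted ring-B alkene over the homoallylic cyclopentene alkene and deliver oxygen to the β face, away from the axial angular methyl, as in epoxidation of 2-ene steroids.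

Step 14
Reactants: 19 epoxy diol
Product: 21 iodo keto ether, via spiro hydroxy enone 20 (not isolated)
Conditions: BF3·OEt2 (2.2 equiv), CH2Cl2, −78 °C; then N-iodosuccinimide, NaHCO3, −78 → 0 °C
Reagents that add atoms: N-iodosuccinimide, O=C1CCC(=O)N1I
Why: BF3 binds the oxirane oxygen, the C–O bond at the fully substituted ring-B carbon ionizes and the CMe2 ring carbon of the cyclopentenol migrates antiperiplanar to it (semipinacol rearrangement of a tertiary 2,3-epoxy alcohol, the closest known reaction type), which makes the carbinol carbon the ketone, expands the cyclopentene to the cyclohexenone of ring C and leaves the former oxirane oxygen as a secondary alkoxide on ring B. N-Iodosuccinimide then activates the only remaining alkene and this oxygen adds to the alkene carbon next to the CMe2 group (iodoetherification), so the three-membered oxirane (O, ring-B CH, spiro carbon) has grown into the five-membered oxolane by taking in the CMe2 carbon and the new O–CH carbon. Ring C arises by the 1,2-alkyl shift (a ring expansion, not a cyclization) and the oxolane closes in the 5-exo-trig mode on the iodonium ion, the 6-endo mode to a bicyclo[2.2.2] ether being disfavoured. The spiro carbon is set by inversion at the migration terminus (the CMe2 carbon enters from the α face, anti to the departing oxygen, which pushes the carbonyl carbon axial), the ring-B O–CH keeps the configuration from the epoxidation, and the two new centres on ring C follow from anti addition with oxygen delivered from the only face the tether allows, the C–I centre being erased in step 15. The step needs opening at the tertiary oxirane carbon (the more cation-stabilizing end), migration of the quaternary CMe2 carbon rather than the CH2 carbon (higher migratory aptitude), no hydride shift to a ring-B ketone (the carbinol oxygen assists the alkyl shift) and no drift of the β,γ-alkene into conjugation before ring closure (−78 °C, aprotic Lewis acid, iodonium source added cold). Both carbinol epimers of 19 should give the same product because that carbon becomes the carbonyl carbon.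

Step 15
Reactants: 21 iodo keto ether
Product: 22 keto ether
Conditions: Bu3SnH (1.05 equiv), Et3B (0.2 equiv), air, toluene, −40 → 0 °C
Reagents that add atoms: none
Why: Radical-chain deiodination with one equivalent of Bu3SnH should be selective because iodine abstraction is about two orders of magnitude faster than bromine abstraction from a secondary bromide; no stereocentre other than the discarded C–I carbon is touched.

Step 16
Reactants: 22 keto ether
Product: 23 target CNP0412361.2
Conditions: Ph3PCH3Br, KOt-Bu, toluene, 80 °C
Reagents that add atoms: methyltriphenylphosphonium bromide, C[P+](c1ccccc1)(c1ccccc1)c1ccccc1.[Br-]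
Why: Wittig methylenation with excess ylide (one equivalent is taken up by the free tertiary hydroxyl) should convert the hindered ketone, which has no β-hydrogen-bearing leaving group and no epimerizable centre next to it, into the exocyclic alkene.

**Compound list**
1 | tert-butyl acetate | CC(=O)OC(C)(C)C | starting material
2 | methacrolein (2-methylprop-2-enal) | CC(=C)C=O | starting material
3 | tert-butyl 3-hydroxy-4-methylpent-4-enoate (racemic) | CC(=C)C(O)CC(=O)OC(C)(C)C | intermediate
4 | tert-butyl 3-(ethenyloxy)-4-methylpent-4-enoate (racemic allyl vinyl ether, not isolated) | C=COC(CC(=O)OC(C)(C)C)C(C)=C | intermediate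
5 | tert-butyl (3E)-4-methyl-7-oxohept-3-enoate | O=CCC/C(C)=C/CC(=O)OC(C)(C)C | intermediate
6 | tert-butyl (3E)-7-hydroxy-4,8-dimethylnona-3,8-dienoate (racemic) | CC(=C)C(O)CC/C(C)=C/CC(=O)OC(C)(C)C | intermediate
7 | 11-tert-butyl 1-methyl (4E,8E)-4,8-dimethylundeca-4,8-dienedioate | COC(=O)CC/C(C)=C/CC/C(C)=C/CC(=O)OC(C)(C)C | intermediate
8 | methyl 3-[(3aS,4S,5S,7aS)-5-bromo-4,7a-dimethyl-2-oxooctahydro-1-benzofuran-4-yl]propanoate (trans-fused lactone, lactone oxygen equatorial, not isolated) | COC(=O)CC[C@]1(C)[C@@H](Br)CC[C@]2(C)OC(=O)C[C@@H]12 | intermediate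
9 | methyl 3-[(3aS,4S,5S,7aR)-5-bromo-4,7a-dimethyl-2-oxooctahydro-1-benzofuran-4-yl]propanoate (cis-fused lactone, lactone oxygen axial and cis to the C-4 methyl, bromine equatorial) | COC(=O)CC[C@]1(C)[C@@H](Br)CC[C@@]2(C)OC(=O)C[C@@H]12 | intermediate
10 | (5aS,6S,8aR,8bS)-6-bromo-5a,8a-dimethyloctahydro-2H-naphtho[1,8-bc]furan-2,3(2aH)-dione (tricyclic β-keto lactone, C-2a epimers and enol) | O=C1CC[C@]2(C)[C@@H](Br)CC[C@@]3(C)OC(=O)C1[C@@H]23 | intermediate
11 | (4aS,5S,8R,8aS)-5-bromo-8-hydroxy-4a,8-dimethyl-2-oxodecahydronaphthalene-1-carboxylic acid (C-1 epimers, not isolated) | O=C1CC[C@]2(C)[C@@H](Br)CC[C@@](C)(O)[C@H]2C1C(=O)O | intermediate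
12 | (4aS,5S,8R,8aS)-5-bromo-8-hydroxy-4a,8-dimethyloctahydronaphthalen-2(1H)-one (trans-decalone; bromine equatorial, hydroxyl axial, both cis to the angular methyl) | O=C1CC[C@]2(C)[C@@H](Br)CC[C@@](C)(O)[C@H]2C1 | intermediate
13 | hydrazone of 12 | NN=C1CC[C@]2(C)[C@@H](Br)CC[C@@](C)(O)[C@H]2C1 | intermediate
14 | (1R,4S,4aS,8aS)-4-bromo-7-iodo-1,4a-dimethyl-1,2,3,4,4a,5,8,8a-octahydronaphthalen-1-ol | IC1=CC[C@]2(C)[C@@H](Br)CC[C@@](C)(O)[C@H]2C1 | intermediate
15 | 2,2-dimethylcyclopentane-1,3-dione | CC1(C)C(=O)CCC1=O | starting material
16 | 3-hydroxy-2,2-dimethylcyclopentan-1-one (racemic) | CC1(C)C(O)CCC1=O | intermediate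
17 | 2,2-dimethylcyclopent-3-en-1-one | CC1(C)C=CCC1=O | intermediate
18 | (1R,4S,4aS,8aS)-4-bromo-7-(1-hydroxy-2,2-dimethylcyclopent-3-en-1-yl)-1,4a-dimethyl-1,2,3,4,4a,5,8,8a-octahydronaphthalen-1-ol (both epimers at the cyclopentenol carbinol carbon) | CC1(C)C=CCC1(O)C1=CC[C@]2(C)[C@@H](Br)CC[C@@](C)(O)[C@H]2C1 | intermediate
19 | epoxy diol: oxirane across the former ring-B alkene of 18, oxygen on the β face (syn to the ring-fusion hydrogen, anti to the angular methyl); both carbinol epimers | CC1(C)C=CCC1(O)[C@@]12O[C@@H]1C[C@]1(C)[C@@H](Br)CC[C@@](C)(O)[C@H]1C2 | intermediate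
20 | spiro hydroxy enone: 2,2-dimethylcyclohex-3-en-1-one ring spiro-joined through its C-6 to the decalin; new secondary hydroxyl equatorial (β) on the neighbouring ring-B carbon, CMe2 carbon on the α face, carbonyl carbon axial (β); not isolated | O=C1CC=CC(C)(C)[C@]12[C@H](O)C[C@]3(C)[C@@H](Br)CC[C@@](C)(O)[C@H]3C2 | intermediate
21 | iodo keto ether: 4-iodo-8,8-dimethyl-6-oxabicyclo[3.2.1]octan-2-one unit fused through C-1 and C-7 to ring B of the bromo hydroxy decalin; iodine anti to the ether oxygen | O=C1C[C@@H](I)[C@@H]2O[C@@H]3C[C@]4(C)[C@@H](Br)CC[C@@](C)(O)[C@H]4C[C@]13C2(C)C | intermediate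
22 | keto ether: 8,8-dimethyl-6-oxabicyclo[3.2.1]octan-2-one unit fused through C-1 and C-7 to ring B of the bromo hydroxy decalin | O=C1CC[C@@H]2O[C@@H]3C[C@]4(C)[C@@H](Br)CC[C@@](C)(O)[C@H]4C[C@]13C2(C)C | intermediate
23 | CNP0412361.2: 8,8-dimethyl-2-methylidene-6-oxabicyclo[3.2.1]octane unit fused through C-1 and C-7 to ring B of the trans-decalin (ether CH of ring C S, ether CH of ring B R, spiro carbon R, ring-fusion CH S, angular C–CH3 S, CHBr S, C(OH)CH3 R) | C=C1CC[C@@H]2O[C@@H]3C[C@]4(C)[C@@H](Br)CC[C@@](C)(O)[C@H]4C[C@]13C2(C)C | target

**Step count and risks**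
Total step count: 16. Longest linear sequence: 14 steps (steps 1–9 and 12–16).

Three steps most likely to fail:

1. Step 14. The rearrangement may take another course (shift of the CH2 ring carbon, hydride shift to a ring-B ketone), or the β,γ-alkene may drift into conjugation under the Lewis acid before the ether closes. The fallback sets out from 19 and comes back at 21. Both hydroxyls are silylated (Me3SiOTf, 2,6-lutidine, CH2Cl2, −78 °C) to give the bis(trimethylsilyl) ether F1. F1 is rearranged at −78 °C with the bulky aluminium Lewis acid MeAl(OAr)2 (Ar = 4-bromo-2,6-di-tert-butylphenyl), a known way to turn epoxy silyl ethers into β-silyloxy ketones with silyl transfer and anti migration, to give the silyloxy ketone F2. HF·pyridine removes both silyl groups so that 20 is isolated, and a separate buffered iodoetherification (N-iodosuccinimide, NaHCO3, MeCN, 0 °C) then gives 21.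

2. Step 5. Facial discrimination in the bromonium transfer may be poor (bromonium exchange between alkenes erodes the enantiomeric excess), and part of the bromonium ion may be intercepted by the distal ester carbonyl. The fallback sets out from 7 and comes back at 9. The cyclization is run without asymmetric induction using the achiral sulfonium reagent Et2SBr·SbCl5Br in MeNO2 at −25 °C, followed by the same TfOH equilibration, and the racemic cis-lactone is resolved by preparative chromatography on a chiral stationary phase. This gives 9 beside the enantiomeric lactone F3, which is set aside.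

3. Step 12. Halogen–metal exchange or elimination at the secondary bromide may compete, and the β,γ-enone may be enolized instead of attacked. The fallback sets out from 14 and comes back at 18 without any organolithium reagent. Carbonylative amidation of 14 (Pd(OAc)2, Xantphos, CO, MeNHOMe·HCl, Et3N, toluene, 80 °C) gives the N-methoxy-N-methylamide F4. Me2C=CHCH2MgCl, which reacts through its tertiary carbon, converts F4 into the α,α-dimethyl β,γ-unsaturated enone F5. CH2=CHCH2MgBr adds 1,2 to give the triene diol F6, and ring-closing metathesis of its two terminal alkenes with second-generation Grubbs catalyst (CH2Cl2, 40 °C) closes the cyclopentene and gives 18.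

**Further compounds**
F1 | step 14 | bis(trimethylsilyl) ether of epoxy diol 19 | CC1(C)C=CCC1(O[Si](C)(C)C)[C@@]12O[C@@H]1C[C@]1(C)[C@@H](Br)CC[C@@](C)(O[Si](C)(C)C)[C@H]1C2
F2 | step 14 | bis(trimethylsilyl) ether of spiro hydroxy enone 20 | O=C1CC=CC(C)(C)[C@]12[C@H](O[Si](C)(C)C)C[C@]3(C)[C@@H](Br)CC[C@@](C)(O[Si](C)(C)C)[C@H]3C2
F3 | step 5 | methyl 3-[(3aR,4R,5R,7aS)-5-bromo-4,7a-dimethyl-2-oxooctahydro-1-benzofuran-4-yl]propanoate (enantiomer of 9) | COC(=O)CC[C@@]1(C)[C@H](Br)CC[C@]2(C)OC(=O)C[C@H]12
F4 | step 12 | (4aS,5S,8R,8aS)-5-bromo-8-hydroxy-N-methoxy-N,4a,8-trimethyl-1,4,4a,5,6,7,8,8a-octahydronaphthalene-2-carboxamide | CON(C)C(=O)C1=CC[C@]2(C)[C@@H](Br)CC[C@@](C)(O)[C@H]2C1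
F5 | step 12 | 1-[(4aS,5S,8R,8aS)-5-bromo-8-hydroxy-4a,8-dimethyl-1,4,4a,5,6,7,8,8a-octahydronaphthalen-2-yl]-2,2-dimethylbut-3-en-1-one | C=CC(C)(C)C(=O)C1=CC[C@]2(C)[C@@H](Br)CC[C@@](C)(O)[C@H]2C1
F6 | step 12 | (1R,4S,4aS,8aS)-4-bromo-7-(4-hydroxy-3,3-dimethylhepta-1,6-dien-4-yl)-1,4a-dimethyl-1,2,3,4,4a,5,8,8a-octahydronaphthalen-1-ol (both carbinol epimers) | C=CCC(O)(C(C)(C)C=C)C1=CC[C@]2(C)[C@@H](Br)CC[C@@](C)(O)[C@H]2C1
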